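**Plan**
1. Retrosynthesis: C9–Cl, C9–CH3, C8–Br and C1=CH2 go back to two ketones (C9, C1), and C3–OH/C4–Br goes back to a C3=C4 alkene. The achiral spiro trienedione 9 that remains is cut at C5–C6, the bond between the two quaternary carbons.
2. Enabling feature: in ring A the spiro carbon C6 lies between an sp2 carbon (C1, a masked ketone) and CMe2 (C5). In ring B it stands 1,4 to the heteroatom-bearing C9. C6 is therefore the para carbon of a phenol and C1 a carbinol, which is the retron of a semipinacol shift of C5 from C1 to C6.
3. Forward: cyclopentenone 3 (ring A with five members, from dione 1) and an aryl Grignard reagent (ring B as arene) give 7. A two-electron oxidation then enlarges ring A to six members and turns ring B into a dienone in one event.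
4. Next come desymmetrising reduction of ring B, the ring A bromohydrin, masking of C9 as an enol silane, methylenation of C1, then Br, CH3 and Cl on ring B, and desilylation.
5. Stereochemistry: C6 comes from a ligand-controlled CuH reduction. C3/C4 come from anti opening of a bromonium ion, with the face chosen by the unlike arms at C6. C8 is set by equilibration to the equatorial bromide (cis to C5). C9 is set by axial methyl delivery, then OH to Cl with retention.

Key step: step 4

Remark on locants: spiro[5.5]undecane locants are kept constant. Ring A is C1 (C=CH2), C2, C3 (CHOH), C4 (CHBr), C5 (CMe2); C6 is the spiro carbon; ring B is C7 (CH2), C8 (CHBr), C9 (CClMe), C10, C11.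
Assumption: (R)-DTBM-SEGPHOS is taken to give the (6R)-enone 11. If a pilot run shows the opposite sense, the equally available (S)-ligand is used.

**Step 1**
Reactants: 1 2,2-dimethylcyclopentane-1,3-dione
Product: 2 keto enol triflate (5,5-dimethyl-4-oxocyclopent-1-en-1-yl trifluoromethanesulfonate)
Conditions: KN(SiMe3)2 (1.05 equiv), THF, −78 °C; PhNTf2, −78 to 0 °C
Reagents that add atoms: N-phenylbis(trifluoromethanesulfonimide), O=S(=O)(N(c1ccccc1)S(=O)(=O)C(F)(F)F)C(F)(F)F
Why: Kinetic enolate O-triflation; the dione has only one kind of enolisable position, so one equivalent of base should give a single mono enol triflate that marks the future C3=C4 bond.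

**Step 2**
Reactants: 2 keto enol triflate
Product: 3 2,2-dimethylcyclopent-3-en-1-one
Conditions: Pd(PPh3)4 (3 mol %), LiCl, Bu3SnH, THF, 50 °C
Reagents that add atoms: none
Why: Palladium-catalysed hydride transfer from tin to a vinyl triflate (Stille-type reduction) runs without base or acid, so the β,γ-alkene should not move into conjugation.

**Step 3**
Reactants: 3 2,2-dimethylcyclopent-3-en-1-one; 4 (4-bromophenoxy)(tert-butyl)dimethylsilane
Product: 7 phenol carbinol (rac-1-(4-hydroxyphenyl)-2,2-dimethylcyclopent-3-en-1-ol), via aryl Grignard reagent 5 (not isolated), via silyl ether carbinol 6 (not isolated)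
Conditions: 4, Mg, THF, reflux; then 3, LaCl3·2LiCl, THF, 0 °C; aq. work-up; then TBAF, THF, 0 °C
Reagents that add atoms: none
Why: Grignard 1,2-addition to a hindered, easily enolised ketone is assisted by LaCl3·2LiCl, which activates the carbonyl and suppresses enolisation, and fluoride then frees the phenol; the carbinol centre forms as a racemate, which is harmless because step 4 destroys it.

**Step 4**
Reactants: 7 phenol carbinol
Product: 9 spiro trienedione (5,5-dimethylspiro[5.5]undeca-3,7,10-triene-1,9-dione), via aryloxyiodane 8 (not isolated)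
Conditions: PhI(OAc)2 (1.1 equiv), (CF3)2CHOH, 0 °C, 10 min; aq. NaHCO3
Reagents that add atoms: none
Why: Ligand exchange at trivalent iodine gives 8; loss of PhI and acetate in the ionising, non-nucleophilic solvent places positive charge on the para carbon C6, and the C1–C5 bond aligned with that empty orbital shifts to C6 while the carbinol oxygen becomes the C1 ketone (semipinacol). The closest known reaction type is the hypervalent-iodine oxidative dearomatisation of 4-(1-hydroxyalkyl)phenols, in which a carbinol substituent moves to the para carbon (oxidative Wagner–Meerwein transposition). Ring A is not closed by a cyclisation but grows from five to six members by a 1,2-alkyl shift that inserts C6 between C1 and C5, and ring B becomes a cross-conjugated dienone at the same time, so the bond between the two quaternary carbons, the spiro atom and both carbonyl handles arise together. No stereocentre is formed, because ring B of 9 has a mirror plane and C6 is only prostereogenic, which is why racemic 7 suffices. The selectivity needed is migration of C5 and not of C2, and it is secured because C5 is tertiary as well as allylic and carries positive charge in the bridged transition state far better than the CH2 group. Short contact at 0 °C and a bicarbonate quench should limit acid-induced dienone–phenol acyl shift of 9.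

**Step 5**
Reactants: 9 spiro trienedione
Product: 11 spiro enone ((6R)-5,5-dimethylspiro[5.5]undeca-3,7-diene-1,9-dione), via silyl dienol ether 10 (not isolated)
Conditions: Cu(OAc)2 (5 mol %), (R)-DTBM-SEGPHOS (5.5 mol %), (EtO)2MeSiH (1.2 equiv), toluene, −20 °C; then aq. citric acid, THF, 0 °C
Reagents that add atoms: none
Why: Ligand-controlled copper hydride conjugate reduction of one of the two enantiotopic C=C bonds (desymmetrisation of a 4,4-disubstituted cyclohexa-2,5-dienone) makes C6 a stereocentre, since the catalyst's face preference combined with hydride entry anti to the bulky C5 side selects one alkene, and storage of the product as 10 until work-up prevents a second reduction.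

**Step 6**
Reactants: 11 spiro enone
Product: 12 bromohydrin ((3S,4S,6R)-4-bromo-3-hydroxy-5,5-dimethylspiro[5.5]undec-7-ene-1,9-dione)
Conditions: NBS (1.05 equiv), acetone/H2O 4:1, 0 °C, dark
Reagents that add atoms: N-bromosuccinimide, O=C1CCC(=O)N1Br; water, O
Why: Bromohydrin formation leaves the electron-poor enone untouched, and water opens the C3/C4 bromonium ion anti at C3 because C4 is neopentyl, which fixes the regiochemistry and the trans relation; the face should follow from the half-chair that puts the flat sp2 arm C7, rather than C11H2, syn-axial to the incoming bromine, so Br ends cis to C7, and any other diastereomer is removed by chromatography.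

**Step 7**
Reactants: 12 bromohydrin
Product: 13 silyl ether ((3S,4S,6R)-4-bromo-3-(tert-butyldimethylsilyloxy)-5,5-dimethylspiro[5.5]undec-7-ene-1,9-dione)
Conditions: TBSOTf, 2,6-lutidine, CH2Cl2, −78 to −40 °C
Reagents that add atoms: tert-butyldimethylsilyl triflate, CC(C)(C)[Si](C)(C)OS(=O)(=O)C(F)(F)F
Why: O-Silylation with a weak, hindered base protects the aldol-type alcohol without E1cB dehydration or epoxide closure.

**Step 8**
Reactants: 13 silyl ether
Product: 14 enol silane ((3S,4S,6R)-4-bromo-3-(tert-butyldimethylsilyloxy)-5,5-dimethyl-9-(triethylsilyloxy)spiro[5.5]undec-8-en-1-one)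
Conditions: RhCl(PPh3)3 (2 mol %), Et3SiH (1.5 equiv), toluene, 50 °C
Reagents that add atoms: triethylsilane, CC[SiH](CC)CC
Why: Rhodium-catalysed 1,4-hydrosilylation of an enone with a monohydrosilane gives the regiodefined C8=C9 enol silane, which masks C9 for step 9 and stores the site of bromination, while the hindered C1 ketone and the neopentyl bromide should stay untouched.

**Step 9**
Reactants: 14 enol silane
Product: 15 methylidene enol silane ((3S,4S,6S)-4-bromo-3-(tert-butyldimethylsilyloxy)-5,5-dimethyl-1-methylidene-9-(triethylsilyloxy)spiro[5.5]undec-8-ene)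
Conditions: Cp2TiMe2 (3 equiv), toluene, 70 °C, dark
Reagents that add atoms: dimethyltitanocene, C[Ti](C)(C1C=CC=C1)C1C=CC=C1
Why: Petasis methylenation uses a small, non-basic titanium methylidene, so the α-quaternary β-silyloxy ketone should be converted without loss of silanol and without attack on the enol silane or the bromide.

**Step 10**
Reactants: 15 methylidene enol silane
Product: 16 bromo ketone ((3S,4S,6S,8S)-4,8-dibromo-3-(tert-butyldimethylsilyloxy)-5,5-dimethyl-1-methylidenespiro[5.5]undecan-9-one)
Conditions: NBS (1.0 equiv), NaHCO3, THF, −78 °C; then LiBr (cat.), acetone, rt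
Reagents that add atoms: N-bromosuccinimide, O=C1CCC(=O)N1Br
Why: Electrophilic bromination of the enol silane outruns attack on the 1,1-disubstituted alkene at low temperature, and bromide-catalysed epimerisation funnels C8 to the equatorial bromide cis to C5, because the axial epimer suffers a 1,3-diaxial clash with the axial C1 substituent of C6.

**Step 11**
Reactants: 16 bromo ketone
Product: 17 tertiary alcohol ((3S,4S,6S,8S,9S)-4,8-dibromo-3-(tert-butyldimethylsilyloxy)-5,5,9-trimethyl-1-methylidenespiro[5.5]undecan-9-ol)
Conditions: AlMe3 (4 equiv), toluene, −78 to −30 °C; aq. potassium sodium tartrate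
Reagents that add atoms: trimethylaluminium, C[Al](C)C
Why: Carbonyl methylation with excess AlMe3 in a hydrocarbon solvent proceeds by axial attack, because the aluminium-bound oxygen is pushed away from the equatorial C8–Br bond (compression effect), giving axial CH3 and equatorial OH trans to Br, and the reagent is neither basic nor halophilic.

**Step 12**
Reactants: 17 tertiary alcohol
Product: 19 protected target ((3S,4S,6S,8S,9S)-4,8-dibromo-9-chloro-3-(tert-butyldimethylsilyloxy)-5,5,9-trimethyl-1-methylidenespiro[5.5]undecane), via imidate salt 18 (not isolated)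
Conditions: Me2C=C(Cl)NMe2 (2 equiv), CH2Cl2, 0 °C to rt
Reagents that add atoms: 1-chloro-N,N,2-trimethylprop-1-en-1-amine, CC(C)=C(Cl)N(C)C
Why: Deoxychlorination of a tertiary alcohol with an α-chloroenamine under neutral conditions; 18 ionises, the neighbouring C8 bromine covers its own face (bromonium-type bridging), and the chloride of the ion pair returns on the face the amide left, so retention is expected and no free acid reaches the methylidene group.

**Step 13**
Reactants: 19 protected target
Product: 20 target ((3S,4S,6S,8S,9S)-4,8-dibromo-9-chloro-5,5,9-trimethyl-1-methylidenespiro[5.5]undecan-3-ol)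
Conditions: HF·pyridine, THF/pyridine, 0 °C to rt
Reagents that add atoms: none
Why: Fluoride-driven Si–O cleavage in a weakly acidic medium avoids the free alkoxide that would close the trans bromohydrin to an epoxide.

**Compound list**
1 | 2,2-dimethylcyclopentane-1,3-dione | CC1(C)C(=O)CCC1=O | starting material
2 | 5,5-dimethyl-4-oxocyclopent-1-en-1-yl trifluoromethanesulfonate | CC1(C)C(=O)CC=C1OS(=O)(=O)C(F)(F)F | intermediate
3 | 2,2-dimethylcyclopent-3-en-1-one | CC1(C)C=CCC1=O | intermediate
4 | (4-bromophenoxy)(tert-butyl)dimethylsilane | CC(C)(C)[Si](C)(C)Oc1ccc(Br)cc1 | starting material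
5 | [4-(tert-butyldimethylsilyloxy)phenyl]magnesium bromide | CC(C)(C)[Si](C)(C)Oc1ccc([Mg]Br)cc1 | intermediate
6 | rac-1-[4-(tert-butyldimethylsilyloxy)phenyl]-2,2-dimethylcyclopent-3-en-1-ol | CC1(C)C=CCC1(O)c1ccc(O[Si](C)(C)C(C)(C)C)cc1 | intermediate
7 | rac-1-(4-hydroxyphenyl)-2,2-dimethylcyclopent-3-en-1-ol | CC1(C)C=CCC1(O)c1ccc(O)cc1 | intermediate
8 | acetoxy(aryloxy)(phenyl)-λ3-iodane of 7 | CC(=O)OI(c1ccccc1)Oc1ccc(cc1)C1(O)CC=CC1(C)C | intermediate
9 | 5,5-dimethylspiro[5.5]undeca-3,7,10-triene-1,9-dione (achiral) | O=C1CC=CC(C)(C)C12C=CC(=O)C=C2 | intermediate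
10 | (6R)-9-[diethoxy(methyl)silyloxy]-5,5-dimethylspiro[5.5]undeca-3,7,9-trien-1-one | O=C1CC=CC(C)(C)[C@]12CC=C(O[Si](C)(OCC)OCC)C=C2 | intermediate
11 | (6R)-5,5-dimethylspiro[5.5]undeca-3,7-diene-1,9-dione | O=C1CC=CC(C)(C)[C@]12CCC(=O)C=C2 | intermediate
12 | (3S,4S,6R)-4-bromo-3-hydroxy-5,5-dimethylspiro[5.5]undec-7-ene-1,9-dione | O=C1C[C@H](O)[C@@H](Br)C(C)(C)[C@]12CCC(=O)C=C2 | intermediate
13 | tert-butyldimethylsilyl ether of 12 | O=C1C[C@H](O[Si](C)(C)C(C)(C)C)[C@@H](Br)C(C)(C)[C@]12CCC(=O)C=C2 | intermediate
14 | (3S,4S,6R)-C8=C9 triethylsilyl enol ether, C1 ketone | O=C1C[C@H](O[Si](C)(C)C(C)(C)C)[C@@H](Br)C(C)(C)[C@]12CCC(O[Si](CC)(CC)CC)=CC2 | intermediate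
15 | (3S,4S,6S)-1-methylidene analogue of 14 | C=C1C[C@H](O[Si](C)(C)C(C)(C)C)[C@@H](Br)C(C)(C)[C@]12CCC(O[Si](CC)(CC)CC)=CC2 | intermediate
16 | (3S,4S,6S,8S)-4,8-dibromo-9-ketone, equatorial C8–Br cis to C5 | C=C1C[C@H](O[Si](C)(C)C(C)(C)C)[C@@H](Br)C(C)(C)[C@]12CCC(=O)[C@@H](Br)C2 | intermediate
17 | (3S,4S,6S,8S,9S)-tertiary alcohol, OH trans to C8–Br | C=C1C[C@H](O[Si](C)(C)C(C)(C)C)[C@@H](Br)C(C)(C)[C@]12CC[C@](C)(O)[C@@H](Br)C2 | intermediate
18 | C9 O-alkyl N,N-dimethylisobutyrimidate chloride of 17 | C=C1C[C@H](O[Si](C)(C)C(C)(C)C)[C@@H](Br)C(C)(C)[C@]12CC[C@](C)(OC(C(C)C)=[N+](C)C)[C@@H](Br)C2.[Cl-] | intermediate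
19 | tert-butyldimethylsilyl ether of the target | C=C1C[C@H](O[Si](C)(C)C(C)(C)C)[C@@H](Br)C(C)(C)[C@]12CC[C@](C)(Cl)[C@@H](Br)C2 | intermediate
20 | (3S,4S,6S,8S,9S)-4,8-dibromo-9-chloro-5,5,9-trimethyl-1-methylidenespiro[5.5]undecan-3-ol | C=C1C[C@H](O)[C@@H](Br)C(C)(C)[C@]12CC[C@](C)(Cl)[C@@H](Br)C2 | target

**Step count**
Total step count: 13. Longest linear sequence: 13 steps (1 to 20); 4 is used as purchased.

**Steps most likely to fail**

Step 4. Capture of the cation by solvent or acetate, fragmentation of the C1–C6 bond, migration of C2, or acid-induced acyl shift of the dienone may outrun the wanted shift.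
- The fallback replaces the oxidatively made cation by a stereodefined epoxide C–O bond and keeps the five-to-six ring enlargement. It sets out from 3.
- 8-Bromo-1,4-dioxaspiro[4.5]dec-7-ene F1 is made from commercial 1,4-dioxaspiro[4.5]decan-8-one with (PhO)3P/Br2 and Et3N. It is lithiated with t-BuLi and added to 3 in the presence of LaCl3·2LiCl to give the allylic alcohol F2.
- Shi epoxidation (fructose-derived ketone or its enantiomer, KHSO5) oxidises the trisubstituted alkene under reagent control to the epoxy alcohol F3. Both carbinol epimers then carry the same epoxide configuration.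
- BF3·OEt2 at −78 °C triggers the semipinacol rearrangement of the 2,3-epoxy alcohol with anti migration of C5. This sets C6 stereospecifically and gives the β-hydroxy ketone ketal F4.
- Aqueous TsOH removes the ketal and the C7 hydroxyl leaves by β-elimination. The route is rejoined at 11 and step 5 is no longer needed.

Step 6. The two arms at C6 may differentiate the faces of the C3=C4 bond only weakly, so facial selectivity of bromonium opening may be poor.
- The fallback separates the two stereochemical problems so that each is under reagent control. It sets out from 9.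
- NBS in aqueous acetone gives the racemic trans bromohydrin F5.
- Kinetic resolution with Candida antarctica lipase B and vinyl acetate should acylate the (3R,4R)-enantiomer to the acetate F7, following the empirical size rule for lipases. This leaves the (3S,4S)-alcohol F6.
- TBSOTf/2,6-lutidine gives the silyl ether F8.
- The ligand-controlled CuH reduction of step 5 then proceeds through the silyl dienol ether F9 and fixes C6 independently of ring A. The route is rejoined at 13.

Step 12. Ionisation at C9 may end in proton loss, in bromine shift with chloride entry at C8, in loss of configuration, or in acid-triggered migration of the methylidene double bond.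
- The fallback finishes ring B while C1 is still a ketone and delivers chloride from a covalently bound leaving group. This is the stereoretentive chlorination of cyclic alcohols through chlorosulfites. It sets out from 14.
- NBS then LiBr gives the bromo diketone F10.
- AlMe3 at −78 °C should attack only the unhindered C9 ketone to give the tertiary alcohol F11.
- SOCl2 gives the chlorosulfite F12, and catalytic TiCl4 collapses it from the front side to the chloride F13.
- Cp2TiMe2 then methylenates C1, and the route is rejoined at 19.

**Further compounds**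
F1 | step 4 | 8-bromo-1,4-dioxaspiro[4.5]dec-7-ene | BrC1=CCC2(CC1)OCCO2
F2 | step 4 | rac-1-(1,4-dioxaspiro[4.5]dec-7-en-8-yl)-2,2-dimethylcyclopent-3-en-1-ol | CC1(C)C=CCC1(O)C1=CCC2(CC1)OCCO2
F3 | step 4 | C6,C7-epoxide of F2 (one epoxide configuration, both carbinol epimers) | CC1(C)C=CCC1(O)[C@@]23CCC4(OCCO4)C[C@@H]2O3
F4 | step 4 | 7-hydroxy-5,5-dimethylspiro[5.5]undec-3-ene-1,9-dione 9-ethylene ketal (C7–OH cis to C1) | O=C1CC=CC(C)(C)[C@]12CCC3(OCCO3)C[C@@H]2O
F5 | step 6 | racemic trans-4-bromo-3-hydroxy-5,5-dimethylspiro[5.5]undeca-7,10-diene-1,9-dione | O=C1CC(O)C(Br)C(C)(C)C12C=CC(=O)C=C2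
F6 | step 6 | (3S,4S)-enantiomer of F5 | O=C1C[C@H](O)[C@@H](Br)C(C)(C)C12C=CC(=O)C=C2
F7 | step 6 | (3R,4R)-acetate | O=C1C[C@@H](OC(C)=O)[C@H](Br)C(C)(C)C12C=CC(=O)C=C2
F8 | step 6 | tert-butyldimethylsilyl ether of F6 | O=C1C[C@H](O[Si](C)(C)C(C)(C)C)[C@@H](Br)C(C)(C)C12C=CC(=O)C=C2
F9 | step 6 | diethoxy(methyl)silyl dienol ether from F8 | O=C1C[C@H](O[Si](C)(C)C(C)(C)C)[C@@H](Br)C(C)(C)[C@]12CC=C(O[Si](C)(OCC)OCC)C=C2
F10 | step 12 | (3S,4S,6R,8S)-4,8-dibromo-1,9-diketone | O=C1C[C@H](O[Si](C)(C)C(C)(C)C)[C@@H](Br)C(C)(C)[C@]12CCC(=O)[C@@H](Br)C2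
F11 | step 12 | C9 tertiary alcohol with C1 ketone | O=C1C[C@H](O[Si](C)(C)C(C)(C)C)[C@@H](Br)C(C)(C)[C@]12CC[C@](C)(O)[C@@H](Br)C2
F12 | step 12 | C9 chlorosulfite | O=C1C[C@H](O[Si](C)(C)C(C)(C)C)[C@@H](Br)C(C)(C)[C@]12CC[C@](C)(OS(=O)Cl)[C@@H](Br)C2
F13 | step 12 | C9 chloride with C1 ketone | O=C1C[C@H](O[Si](C)(C)C(C)(C)C)[C@@H](Br)C(C)(C)[C@]12CC[C@](C)(Cl)[C@@H](Br)C2
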